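Seconds are the unit to count in here, and a carrier in the first phase alternates between two jobs: salt from the second phase recharges spent carrier to fresh carrier, and fresh carrier turns starting material into product.

| flask | starting material | salt in the second phase | spent carrier | added ligand | time | volume of the second phase over the first |
|---|---|---|---|---|---|---|
| autumn | 2.0 mM | 2.00 mM | 98 µM | 0.0060 mM | 25 s | 1.0 |
| dusk | 2.0 mM | 2.00 mM | 98 µM | 0.012 mM | 25 s | 1.0 |
| midnight | 2.0 mM | 2.00 mM | 98 µM | 0.025 mM | 25 s | 1.0 |
| dawn | 2.0 mM | 2.00 mM | 98 µM | 0.050 mM | 25 s | 1.0 |
| spring | 2.0 mM | 2.00 mM | 98 µM | 0.10 mM | 25 s | 1.0 |

    spent carrier + salt in the second phase ⇌ fresh carrier + spent salt in the second phase (K1 = 0.67, k1 = 1300 M⁻¹ s⁻¹)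
    starting material + fresh carrier → product + spent carrier (k2 = 2700 M⁻¹ s⁻¹)
    added ligand + fresh carrier ⇌ idle complex, settled at all times (K3 = 9800 M⁻¹)

- amount of product at the end, in percent of the starting material charged for autumn, dusk, midnight, dawn, spring, in this order
- the course of these numbers from the first flask to the last (falls, then rises / hardly changes / rises all the way / falls all the way / rises, then falls)

- in the second phase: salt in the second phase, spent salt in the second phase; everything else is in the first
- charges count per volume of the first phase; a concentration in a rate is the amount of a species over the volume of its own phase; every rate counts per litre of the first phase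
- "hardly changes" means that all values lie within two and a half points (for a concentration: within two and a half percent of the largest)
- run time (autumn): 25 s

Let f be the fraction of the charge of starting material left. Salt is charged alike and pays one for each product, so I take the same f for salt, and the rest of its charge is spent salt.

May I treat the carrier as balanced? In autumn fresh carrier has a half-life of 0.13 s by the second step alone at the charges, far shorter than the 25 s of the run, so I set its making equal to its loss.

How, then, is the catalyst split? Dividing the rate that makes fresh carrier by the rates that remove it, time drops out: fresh over spent is the first constant times f, over the second constant times f plus the reverse constant 1940 M⁻¹ s⁻¹ times the rest. This starts at 0.481 and reaches 0.153 at f = 0.250. This fresh-to-spent ratio is smaller than 1, so spent carrier is the resting state of the round.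

What does the ligand take? Idle complex over fresh carrier is the third constant times the ligand, 0.0588 in autumn and 0.980 in spring. I take the ligand as charged, which counts it somewhat high. This term joins the sum of the catalyst's forms, so at the same f fresh carrier's share shrinks.

Integrating the second step's rate over f gives a logarithmic term, which carries the ligand, and a reciprocal term, which carries the reverse step. The time to reach f = 0.250 is 25.5 s in autumn and 30.4 s in spring. Near there f moves by 0.00869 s⁻¹ in autumn and 0.00775 s⁻¹ in spring. Stepping back to 25 s, I reckon 74.5% in autumn and 70.8% in spring. That is a fall of 3.7 percentage points against the 2.5 points of "hardly changes", and the reckoned time grows steadily with the ligand, so the course I commit to is this: falls all the way.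

The forecast gives 73.6% for autumn and 69.9% for spring, falls all the way, on the grounds that the “ligand only parks fresh carrier as idle complex”, and it stands 0.90 points below my autumn figure.

The run gives 74.0%, 73.8%, 73.3%, 72.2% and 70.1%: falls all the way. In autumn at 25.0 s, spent carrier has a half-life of 1.1 s by the forward rate of the first step alone, far shorter than the run, and fresh over spent stands at 0.154 against the reckoned 0.153. In spring at 25.0 s, the same ratio fed with 29.9% of the starting material and 28.7% of the salt gives 0.170, the flask shows 0.172, and idle complex holds 11.3% of the catalyst.

All constants were set for the occasion; the result is computed.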